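## Retrosynthetic overview

1. The target is taken back to a bicyclic 7,12,14-triketone acid by three late operations: oxidation at C11 (hydroxyquinone), O-methylation of the C3 acid, and dehydrogenation of ring C.
2. The strategy rests on ring C: its unit C11–C12(O)–C13(isopropyl)–C14(O) is an α-isopropylacetoacetate whose ends sit on C9 and C8, the β- and α-carbons of the C7 enone of ring B. Disconnecting C9–C11 (Mukaiyama–Michael) and C8–C14 (Dieckmann) gives a formal [4+2] annulation of a 2-isopropyl-1,3-bis(silyloxy)diene (four carbons) with the ring B enone (two carbons).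
3. The ring B enone acid comes from a desymmetrising copper-catalysed isopropenyl addition to a prochiral 4,4-disubstituted cyclohexa-2,5-dienone, which sets C5 and C10. The dienone comes from propanal, methyl acrylate and methyl vinyl ketone by enamine Michael addition, Robinson annulation and dehydrogenation.
4. The diene comes from methyl acetoacetate by isopropylation and two silylations.
5. Ring order: ring B first, ring C second (key step), then aromatisation of ring C and oxidation to the hydroxyquinone last.

Key step: step 9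

Assumption (numbering): locants C1–C14 in the text follow the abietane skeleton: ring B = C5–C10, ring C = C8, C9, C11–C14, side chain C1–C3 on C10, isopropenyl on C5.

Assumption (ligand sense): the ligand enantiomer named in step 4 is the one expected, by analogy with additions to cyclohex-2-enone, to give the (6S) centre; its mirror image is used if the sense proves opposite.

## Route

Step 1
Reactants: 1 propanal; 2 methyl acrylate
Product: 4 methyl 4-methyl-5-oxopentanoate (racemic), via enamine 3 (not isolated)
Conditions: pyrrolidine, K2CO3, 0 °C to rt; then 2, MeCN, reflux; then AcOH/H2O, reflux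
Reagents that add atoms: water, O
Why: Stork enamine alkylation: the pyrrolidine enamine of propanal adds through its β-carbon to methyl acrylate and hydrolysis returns the α-branched aldehyde; the new centre is racemic and is erased in step 3.

Step 2
Reactants: 4 methyl 4-methyl-5-oxopentanoate; 5 methyl vinyl ketone
Product: 8 methyl 3-(1-methyl-4-oxocyclohex-2-en-1-yl)propanoate (racemic), via keto aldehyde 6 (not isolated), via ketol 7 (not isolated)
Conditions: conc. H2SO4 (cat.), toluene, 45 °C, then reflux (Dean–Stark)
Reagents that add atoms: none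
Why: Acid-catalysed Robinson annulation (Michael addition of the aldehyde enol, aldol closure, dehydration) is the standard route from α-branched aldehydes to 4,4-disubstituted cyclohex-2-enones; the quaternary centre is racemic at this stage.

Step 3
Reactants: 8 methyl 3-(1-methyl-4-oxocyclohex-2-en-1-yl)propanoate
Product: 9 methyl 3-(1-methyl-4-oxocyclohexa-2,5-dien-1-yl)propanoate (achiral, prochiral)
Conditions: DDQ, 1,4-dioxane, reflux
Reagents that add atoms: none
Why: DDQ dehydrogenation of a 4,4-disubstituted cyclohexenone cannot go on to a phenol and should stop at the cross-conjugated dienone, which removes the stereocentre and leaves two enantiotopic enone units.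

Step 4
Reactants: 9 methyl 3-(1-methyl-4-oxocyclohexa-2,5-dien-1-yl)propanoate
Product: 11 methyl 3-[(1R,6S)-1-methyl-4-oxo-6-(prop-1-en-2-yl)cyclohex-2-en-1-yl]propanoate (isopropenyl cis to the ring methyl and trans to the propanoate chain), via magnesium dienolate 10 (not isolated)
Conditions: isopropenylmagnesium bromide (1.15 equiv), CuBr·SMe2 (5 mol %), (R)-1-[(S)-2-(diphenylphosphino)ferrocenyl]ethyldicyclohexylphosphine (6 mol %), tBuOMe, −78 °C; aq NH4Cl
Reagents that add atoms: isopropenylmagnesium bromide, C=C(C)[Mg]Br
Why: Copper-catalysed asymmetric conjugate addition of a Grignard reagent to one of two enantiotopic enones: the chiral copper–diphosphine complex fixes the face of attack at the β-carbon and so the (6S) centre, the (1R) quaternary centre follows from attack on the ring face that carries the methyl group, anti to the longer propanoate chain (a modest substrate bias, the C1 epimer being removed by chromatography), and the adduct stays a magnesium dienolate until the quench, which should prevent a second addition.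

Step 5
Reactants: 11 methyl 3-[(1R,6S)-1-methyl-4-oxo-6-(prop-1-en-2-yl)cyclohex-2-en-1-yl]propanoate
Product: 12 3-[(1R,6S)-1-methyl-4-oxo-6-(prop-1-en-2-yl)cyclohex-2-en-1-yl]propanoic acid
Conditions: LiOH·H2O, THF/H2O, 0 °C to rt; then 1 M HCl to pH 3
Reagents that add atoms: lithium hydroxide, [Li+].[OH-]
Why: Saponification of the methyl ester; neither stereocentre can enolise (one is β to the ketone, the other quaternary), so the configuration should be kept.

Step 6
Reactants: 13 methyl acetoacetate
Product: 14 methyl 2-acetyl-3-methylbutanoate (methyl 2-isopropylacetoacetate, racemic)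
Conditions: NaOMe, MeOH, then 2-iodopropane, reflux
Reagents that add atoms: 2-iodopropane, CC(C)I
Why: Acetoacetic ester alkylation with a secondary iodide, run in methanol to favour C- over O-alkylation.

Step 7
Reactants: 14 methyl 2-acetyl-3-methylbutanoate
Product: 15 methyl 3-methyl-2-[1-(trimethylsilyloxy)ethylidene]butanoate (E/Z mixture)
Conditions: TMSCl, Et3N, toluene, rt
Reagents that add atoms: chlorotrimethylsilane, C[Si](C)(C)Cl
Why: O-silylation of the enolised β-keto ester, the first stage of the standard two-stage preparation of 1,3-bis(silyloxy)-1,3-dienes.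

Step 8
Reactants: 15 methyl 3-methyl-2-[1-(trimethylsilyloxy)ethylidene]butanoate
Product: 17 2-isopropyl-1-methoxy-1,3-bis(trimethylsilyloxy)buta-1,3-diene, via lithium dienolate 16 (not isolated)
Conditions: LiN(iPr)2, THF, −78 °C; TMSCl, −78 to 0 °C
Reagents that add atoms: chlorotrimethylsilane, C[Si](C)(C)Cl
Why: Kinetic γ-deprotonation of the silyloxy enoate gives the lithium dienolate, which is O-silylated to the acetoacetate dianion equivalent.

Step 9
Reactants: 12 3-[(1R,6S)-1-methyl-4-oxo-6-(prop-1-en-2-yl)cyclohex-2-en-1-yl]propanoic acid; 17 2-isopropyl-1-methoxy-1,3-bis(trimethylsilyloxy)buta-1,3-diene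
Product: 20 3-[(1R,2S)-1-methyl-4,5,7-trioxo-6-(propan-2-yl)-2-(prop-1-en-2-yl)decahydronaphthalen-1-yl]propanoic acid (C4a, C6 and C8a unassigned; mixture of enol tautomers), via silyl ester 18 (not isolated), via Michael adduct 19 (not isolated)
Conditions: TMSCl, Et3N, CH2Cl2, 0 °C; TiCl4, then 17 (1.5 equiv), −78 to −40 °C; aq NaHCO3, then HCl to pH 3; crude in NaOMe (6 equiv), MeOH, 65 °C; aq HCl
Reagents that add atoms: none
Why: TiCl4 binds the C7 carbonyl and the unsubstituted diene terminus (C11) adds to C9 in a Mukaiyama–Michael reaction, which leaves the δ-keto β-keto ester 19 after work-up; with methoxide the C8 enolate of the C7 ketone then attacks ester carbon C14 and expels methoxide, and the doubly stabilised triketone enolate formed makes this Dieckmann closure irreversible. The closest known reactions are the TiCl4-mediated conjugate addition of 1,3-bis(silyloxy)-1,3-dienes to cyclic enones and the Michael–Dieckmann annulation of ester-stabilised nucleophiles with cyclohexenones, here applied to a hindered substrate. Ring C closes by 6-exo-trig acyl substitution of C8 on C14. The new centres C8, C9 and C13 form without control and are erased on aromatisation, while C5 and C10 cannot enolise and are untouched. The step needs 1,4- rather than 1,2-addition at a β-carbon next to the quaternary C10 (Mukaiyama–Michael additions are known even for β,β-disubstituted enones) and closure from C8 onto C14 only; this is secured because C3 is a silyl ester under TiCl4 and a carboxylate under methoxide, so no second ester is open to attack, and because aldol attack of C13 on C7 would give a strained bridged ring that reverts and closure from C6 would need an eight-membered ring.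

Step 10
Reactants: 20 3-[(1R,2S)-1-methyl-4,5,7-trioxo-6-(propan-2-yl)-2-(prop-1-en-2-yl)decahydronaphthalen-1-yl]propanoic acid
Product: 21 3-[(1S,2S)-5,7-dihydroxy-1-methyl-4-oxo-6-(propan-2-yl)-2-(prop-1-en-2-yl)-1,2,3,4-tetrahydronaphthalen-1-yl]propanoic acid
Conditions: DDQ (1.1 equiv), 1,4-dioxane, 80 °C
Reagents that add atoms: none
Why: Oxidative aromatisation: DDQ abstracts hydride from C11 of the enolised triketone and loss of the C9 proton gives the 12,14-dihydroxy aromatic ring, an acylresorcinol stabilised by the hydrogen bond from 14-OH to the C7 ketone; C8, C9 and C13 become sp2 and C5 and C10 are not touched.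

Step 11
Reactants: 21 3-[(1S,2S)-5,7-dihydroxy-1-methyl-4-oxo-6-(propan-2-yl)-2-(prop-1-en-2-yl)-1,2,3,4-tetrahydronaphthalen-1-yl]propanoic acid
Product: 22 methyl 3-[(1S,2S)-5,7-dihydroxy-1-methyl-4-oxo-6-(propan-2-yl)-2-(prop-1-en-2-yl)-1,2,3,4-tetrahydronaphthalen-1-yl]propanoate
Conditions: trimethylsilyldiazomethane (1.05 equiv), toluene/MeOH 4:1, 0 °C
Reagents that add atoms: trimethylsilyldiazomethane, C[Si](C)(C)C=[N+]=[N-]
Why: Trimethylsilyldiazomethane in methanol esterifies a carboxylic acid far faster than it methylates phenols, one of which is also locked in a hydrogen bond to the C7 ketone.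

Step 12
Reactants: 22 methyl 3-[(1S,2S)-5,7-dihydroxy-1-methyl-4-oxo-6-(propan-2-yl)-2-(prop-1-en-2-yl)-1,2,3,4-tetrahydronaphthalen-1-yl]propanoate
Product: 23 methyl 3-[(1S,2S)-7-hydroxy-1-methyl-4,5,8-trioxo-6-(propan-2-yl)-2-(prop-1-en-2-yl)-1,2,3,4,5,8-hexahydronaphthalen-1-yl]propanoate (CNP0308749.1)
Conditions: K2[ON(SO3)2] (2.5 equiv), KH2PO4 buffer, acetone/H2O, rt
Reagents that add atoms: potassium nitrosodisulfonate, [K+].[K+].[O]N(S(=O)(=O)[O-])S(=O)(=O)[O-]
Why: Teuber oxidation: the nitrosodisulfonate radical forms the phenoxyl radical and transfers oxygen to C11, the only unsubstituted ring carbon (para to 14-OH, ortho to 12-OH), which gives the 12-hydroxy-11,14-quinone directly, the ortho-quinone from the other phenol being its tautomer.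

## Compound list

1 | propanal | CCC=O | starting material
2 | methyl acrylate | C=CC(=O)OC | starting material
3 | 1-[(E)-prop-1-en-1-yl]pyrrolidine | C/C=C/N1CCCC1 | intermediate
4 | methyl 4-methyl-5-oxopentanoate (racemic) | COC(=O)CCC(C)C=O | intermediate
5 | methyl vinyl ketone | CC(=O)C=C | starting material
6 | methyl 4-formyl-4-methyl-7-oxooctanoate (racemic) | COC(=O)CCC(C)(C=O)CCC(C)=O | intermediate
7 | methyl 3-(2-hydroxy-1-methyl-4-oxocyclohexyl)propanoate (stereoisomer mixture) | COC(=O)CCC1(C)CCC(=O)CC1O | intermediate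
8 | methyl 3-(1-methyl-4-oxocyclohex-2-en-1-yl)propanoate (racemic) | COC(=O)CCC1(C)CCC(=O)C=C1 | intermediate
9 | methyl 3-(1-methyl-4-oxocyclohexa-2,5-dien-1-yl)propanoate | COC(=O)CCC1(C)C=CC(=O)C=C1 | intermediate
10 | bromomagnesium (3S,4R)-4-(3-methoxy-3-oxopropyl)-4-methyl-3-(prop-1-en-2-yl)cyclohexa-1,5-dien-1-olate | C=C(C)[C@@H]1C=C(O[Mg]Br)C=C[C@@]1(C)CCC(=O)OC | intermediate
11 | methyl 3-[(1R,6S)-1-methyl-4-oxo-6-(prop-1-en-2-yl)cyclohex-2-en-1-yl]propanoate | C=C(C)[C@@H]1CC(=O)C=C[C@@]1(C)CCC(=O)OC | intermediate
12 | 3-[(1R,6S)-1-methyl-4-oxo-6-(prop-1-en-2-yl)cyclohex-2-en-1-yl]propanoic acid | C=C(C)[C@@H]1CC(=O)C=C[C@@]1(C)CCC(=O)O | intermediate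
13 | methyl acetoacetate | CC(=O)CC(=O)OC | starting material
14 | methyl 2-acetyl-3-methylbutanoate (racemic) | CC(=O)C(C(C)C)C(=O)OC | intermediate
15 | methyl 3-methyl-2-[1-(trimethylsilyloxy)ethylidene]butanoate (E/Z mixture) | COC(=O)C(C(C)C)=C(C)O[Si](C)(C)C | intermediate
16 | lithium 1-methoxy-2-(propan-2-yl)-3-(trimethylsilyloxy)buta-1,3-dien-1-olate | C=C(O[Si](C)(C)C)C(C(C)C)=C(OC)O[Li] | intermediate
17 | 2-isopropyl-1-methoxy-1,3-bis(trimethylsilyloxy)buta-1,3-diene | C=C(O[Si](C)(C)C)C(C(C)C)=C(OC)O[Si](C)(C)C | intermediate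
18 | trimethylsilyl 3-[(1R,6S)-1-methyl-4-oxo-6-(prop-1-en-2-yl)cyclohex-2-en-1-yl]propanoate | C=C(C)[C@@H]1CC(=O)C=C[C@@]1(C)CCC(=O)O[Si](C)(C)C | intermediate
19 | 3-[(1R,2S)-6-[4-methoxy-2,4-dioxo-3-(propan-2-yl)butyl]-1-methyl-4-oxo-2-(prop-1-en-2-yl)cyclohexyl]propanoic acid (ring C6 and side-chain C3 unassigned) | C=C(C)[C@@H]1CC(=O)CC(CC(=O)C(C(C)C)C(=O)OC)[C@@]1(C)CCC(=O)O | intermediate
20 | 3-[(1R,2S)-1-methyl-4,5,7-trioxo-6-(propan-2-yl)-2-(prop-1-en-2-yl)decahydronaphthalen-1-yl]propanoic acid (C4a, C6, C8a unassigned) | C=C(C)[C@@H]1CC(=O)C2C(=O)C(C(C)C)C(=O)CC2[C@@]1(C)CCC(=O)O | intermediate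
21 | 3-[(1S,2S)-5,7-dihydroxy-1-methyl-4-oxo-6-(propan-2-yl)-2-(prop-1-en-2-yl)-1,2,3,4-tetrahydronaphthalen-1-yl]propanoic acid | C=C(C)[C@@H]1CC(=O)c2c(O)c(C(C)C)c(O)cc2[C@@]1(C)CCC(=O)O | intermediate
22 | methyl 3-[(1S,2S)-5,7-dihydroxy-1-methyl-4-oxo-6-(propan-2-yl)-2-(prop-1-en-2-yl)-1,2,3,4-tetrahydronaphthalen-1-yl]propanoate | C=C(C)[C@@H]1CC(=O)c2c(O)c(C(C)C)c(O)cc2[C@@]1(C)CCC(=O)OC | intermediate
23 | methyl 3-[(1S,2S)-7-hydroxy-1-methyl-4,5,8-trioxo-6-(propan-2-yl)-2-(prop-1-en-2-yl)-1,2,3,4,5,8-hexahydronaphthalen-1-yl]propanoate | C=C(C)[C@@H]1CC(=O)C2=C(C(=O)C(O)=C(C(C)C)C2=O)[C@@]1(C)CCC(=O)OC | target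

## Step count and risks

Total step count: 12. Longest linear sequence: 9 steps (steps 1, 2, 3, 4, 5, 9, 10, 11, 12); steps 6–8 form the three-step side branch to the diene.

The three steps most likely to fail:

**Step 9 (key step).** The conjugate addition may stall or turn to 1,2-addition at the crowded C9 next to the quaternary C10. The C8 enolate may also fail to acylate on the ester of an enolised β-keto ester. The fallback sets out from 12 and comes back at 20; it is a base-mediated Michael–Claisen sequence of the dimedone type with a doubly activated donor. Dimethyl 3-oxopentanedioate would be isopropylated (2-iodopropane, K2CO3, acetone) to dimethyl 3-oxo-2-(propan-2-yl)pentanedioate F1. Heating F1 with 12 and NaOMe in MeOH should add the methylene carbon of F1 to C9 and close C8 onto the ester beside the isopropyl carbon, giving 3-[(1R,2S)-8-(methoxycarbonyl)-1-methyl-4,5,7-trioxo-6-(propan-2-yl)-2-(prop-1-en-2-yl)decahydronaphthalen-1-yl]propanoic acid F2. Aqueous NaOH followed by HCl with warming should hydrolyse and decarboxylate the β-keto ester at C11 to give 20.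

**Step 4.** Facial discrimination between the methyl group and the propanoate chain at C10 may be weak, giving a poor ratio of C10 epimers, and an alkenyl Grignard reagent may give low enantioselectivity. The fallback sets out from 4 and 5 and comes back at 11; it fixes C10 before C5. An enantioselective Robinson annulation of 4 with 5 under a proline sulfonamide organocatalyst, N-(4-dodecylphenylsulfonyl)pyrrolidine-2-carboxamide of the required handedness, would give methyl 3-[(1S)-1-methyl-4-oxocyclohex-2-en-1-yl]propanoate F3. The copper-catalysed isopropenyl addition of step 4 is then applied to this single enantiomer, so that the ligand alone sets the face at the β-carbon, giving methyl 3-[(1S,2S)-1-methyl-4-oxo-2-(prop-1-en-2-yl)cyclohexyl]propanoate F4. Kinetic enolisation away from the branched carbon (LiN(iPr)2, TMSCl, THF, −78 °C) would give methyl 3-[(1R,6S)-1-methyl-6-(prop-1-en-2-yl)-4-(trimethylsilyloxy)cyclohex-3-en-1-yl]propanoate F5. Saegusa–Ito oxidation (Pd(OAc)2, MeCN) would then return 11.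

**Step 10.** Dehydrogenation of ring C may be incomplete, and DDQ may instead attack the allylic positions of the isopropenyl group or dehydrogenate ring B. The fallback sets out from 20 and comes back at 21; it replaces hydride abstraction by halogenation and dehydrohalogenation. N-Chlorosuccinimide in CH2Cl2 at 0 °C would chlorinate a carbon between two carbonyls, drawn as the C13 chloride 3-[(1R,2S)-6-chloro-1-methyl-4,5,7-trioxo-6-(propan-2-yl)-2-(prop-1-en-2-yl)decahydronaphthalen-1-yl]propanoic acid F6; the C8 chloride would eliminate to the same product. Heating with LiCl in DMF should eliminate HCl through the C11 enol and tautomerise to 21.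

## Further compounds

F1 | step 9 | dimethyl 3-oxo-2-(propan-2-yl)pentanedioate | COC(=O)CC(=O)C(C(C)C)C(=O)OC
F2 | step 9 | 3-[(1R,2S)-8-(methoxycarbonyl)-1-methyl-4,5,7-trioxo-6-(propan-2-yl)-2-(prop-1-en-2-yl)decahydronaphthalen-1-yl]propanoic acid | C=C(C)[C@@H]1CC(=O)C2C(=O)C(C(C)C)C(=O)C(C(=O)OC)C2[C@@]1(C)CCC(=O)O
F3 | step 4 | methyl 3-[(1S)-1-methyl-4-oxocyclohex-2-en-1-yl]propanoate | C1=CC(=O)CC[C@@]1(C)CCC(=O)OC
F4 | step 4 | methyl 3-[(1S,2S)-1-methyl-4-oxo-2-(prop-1-en-2-yl)cyclohexyl]propanoate | C=C(C)[C@@H]1CC(=O)CC[C@@]1(C)CCC(=O)OC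
F5 | step 4 | methyl 3-[(1R,6S)-1-methyl-6-(prop-1-en-2-yl)-4-(trimethylsilyloxy)cyclohex-3-en-1-yl]propanoate | C=C(C)[C@@H]1CC(O[Si](C)(C)C)=CC[C@@]1(C)CCC(=O)OC
F6 | step 10 | 3-[(1R,2S)-6-chloro-1-methyl-4,5,7-trioxo-6-(propan-2-yl)-2-(prop-1-en-2-yl)decahydronaphthalen-1-yl]propanoic acid | C=C(C)[C@@H]1CC(=O)C2C(=O)C(Cl)(C(C)C)C(=O)CC2[C@@]1(C)CCC(=O)O
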